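Assumption: the target (6-prenylmorin, C20H18O7) has no stereocentre and no stereogenic double bond, so there is no enantiomer to control. Commercial morin hydrate is dried before use.

**Retrosynthetic overview**
1. Ring order: no ring is built. Rings A, C and B are bought together as morin 1, and its 3,7,2',4'-tetraacetate 2 leaves only the chelated 5-OH free.
2. Prenyl carbons: 2-methylbut-3-en-2-ol 3, activated through its alkoxide 4 as the mixed carbonate 5.
3. Key disconnection: the C5–O–C(CH3)2 aryl ether bond of 6, made from 2 and 5.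
4. The C6–prenyl bond of 8 is the retro-[3,3] image of that ether, through dienone 7, so the C–O bond fixes the regiochemistry.
5. Target 9 comes from 8 by removal of the four acetates.

**Route**

Step 1
Reactants: 1 morin
Product: 2 3,7,2',4'-tetra-O-acetylmorin (5-OH free)
Conditions: Ac2O (4.3 equiv), pyridine, 0 °C → rt, 6 h
Reagents that add atoms: acetic anhydride, CC(=O)OC(C)=O
Why: Kinetically controlled O-acetylation works because the 5-OH is held in a strong six-membered hydrogen bond to C4=O and is the least nucleophilic hydroxyl, so about four equivalents of anhydride esterify 3-, 7-, 2'- and 4'-OH and leave it free; no stereocentre is formed.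

Step 2
Reactants: 3 2-methylbut-3-en-2-ol
Product: 5 tert-butyl (2-methylbut-3-en-2-yl) carbonate, via lithium 2-methylbut-3-en-2-olate 4 (not isolated)
Conditions: n-BuLi (1.05 equiv), THF, −78 → 0 °C; Boc2O (1.05 equiv), 0 °C → rt; H2O quench
Reagents that add atoms: di-tert-butyl dicarbonate, CC(C)(C)OC(=O)OC(=O)OC(C)(C)C
Why: O-acylation of a preformed tertiary lithium alkoxide with Boc2O (mixed carbonate formation) is fast and is made irreversible by loss of CO2 from the tert-butyl carbonate leaving group.

Step 3
Reactants: 2 3,7,2',4'-tetra-O-acetylmorin; 5 tert-butyl (2-methylbut-3-en-2-yl) carbonate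
Product: 8 3,7,2',4'-tetra-O-acetyl-6-prenylmorin, via 5-O-(1,1-dimethylallyl) ether 6 (not isolated), via C6-prenyl cyclohexadienone 7 (not isolated)
Conditions: 5 (1.3 equiv), Pd2(dba)3·CHCl3 (2.5 mol %), Xantphos (6 mol %), THF, 0 °C, 3 h; thiol-silica, filter; swap to PhMe, 100 °C, 4 h
Reagents that add atoms: none
Why: Proposed new method: decarboxylative Tsuji–Trost O-tert-prenylation has not been shown on a chelated peri-hydroxy-carbonyl phenol such as a flavonol 5-OH; ionisation of 5 by Pd(0) releases CO2 and t-BuO−, which irreversibly deprotonates the hydrogen-bonded 5-OH, and the freed phenoxide ion-pairs with the cationic (1,1-dimethyl-π-allyl)Pd and attacks its tertiary terminus under kinetic control, because the wide bite angle of Xantphos lengthens the Pd–C(CH3)2 bond and concentrates positive charge there, so forming the C5–O–C(CH3)2 bond of 6; removing Pd then blocks re-ionisation to the linear prenyl ether and any second prenylation, and peri strain plus the gem-dimethyl group drive a mild ortho-Claisen [3,3] shift to C6 (the only free ortho carbon, C4a being blocked), which inverts the allyl unit to a normal prenyl group in dienone 7, whose enolisation is faster than a Cope shift to C8 (that shift would build a quaternary carbon) and gives 8; closest known reaction type: Pd-catalysed reverse-prenyl etherification of unhindered phenols followed by aromatic Claisen rearrangement; the transient C6 stereocentre of 7 is erased on rearomatisation.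

Step 4
Reactants: 8 3,7,2',4'-tetra-O-acetyl-6-prenylmorin
Product: 9 6-prenylmorin (target)
Conditions: K2CO3 (6 equiv), degassed MeOH, Ar, 0 °C → rt, 1 h; 1 M HCl to pH 3 at 0 °C
Reagents that add atoms: none
Why: Base-mediated transesterification (Zemplén-type methanolysis) cleaves the three aryl acetates and the enol acetate rapidly while the prenyl alkene and the chromone are inert, and oxygen is excluded because flavonol polyphenolates autoxidise.

**Compound list**
1 | morin, 2-(2,4-dihydroxyphenyl)-3,5,7-trihydroxy-4H-chromen-4-one | O=c1c(O)c(-c2ccc(O)cc2O)oc2cc(O)cc(O)c12 | starting material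
2 | 3,7,2',4'-tetra-O-acetylmorin (5-OH free) | O=c1c(OC(C)=O)c(-c2ccc(OC(C)=O)cc2OC(C)=O)oc2cc(OC(C)=O)cc(O)c12 | intermediate
3 | 2-methylbut-3-en-2-ol | CC(C)(O)C=C | starting material
4 | lithium 2-methylbut-3-en-2-olate | [Li+].[O-]C(C)(C)C=C | intermediate
5 | tert-butyl (2-methylbut-3-en-2-yl) carbonate | CC(C)(C)OC(=O)OC(C)(C)C=C | intermediate
6 | 3,7,2',4'-tetra-O-acetyl-5-O-(1,1-dimethylallyl)morin | O=c1c(OC(C)=O)c(-c2ccc(OC(C)=O)cc2OC(C)=O)oc2cc(OC(C)=O)cc(OC(C)(C)C=C)c12 | intermediate
7 | C6-prenyl cyclohexa-2,4-dienone tautomer of 8 (5-oxo, C6 sp3, racemic, transient) | CC(C)=CCC1C(OC(C)=O)=CC2=C(C1=O)C(=O)C(OC(C)=O)=C(O2)c1ccc(OC(C)=O)cc1OC(C)=O | intermediate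
8 | 3,7,2',4'-tetra-O-acetyl-6-prenylmorin | CC(C)=CCc1c(OC(C)=O)cc2oc(-c3ccc(OC(C)=O)cc3OC(C)=O)c(OC(C)=O)c(=O)c2c1O | intermediate
9 | 6-prenylmorin, 2-(2,4-dihydroxyphenyl)-3,5,7-trihydroxy-6-(3-methylbut-2-enyl)-4H-chromen-4-one | CC(C)=CCc1c(O)cc2oc(-c3ccc(O)cc3O)c(O)c(=O)c2c1O | target

**Totals**
Total step count: 4.
Longest linear sequence: 3 (1 → 2 → 8 → 9).

**Three steps most likely to fail**

Step 3 (the new step).
- Risks: the hindered, chelated phenoxide may attack the primary allyl terminus and give the linear ether, which would lead to 8-prenyl products. Phenoxide-mediated acetyl scrambling may occur. Ether 6 may lose isoprene on heating.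
- Fallback (known chemistry): this sets out from 2. Mitsunobu etherification with 3-methylbut-2-en-1-ol (PPh3, DIAD, THF, 0 °C → rt) works on the chelated 5-OH of acetylated flavonoids. It gives 3,7,2',4'-tetra-O-acetyl-5-O-prenylmorin F1. Stirring this ether with Montmorillonite K10 in CH2Cl2 at 0 °C → rt triggers the established acid-clay [1,3] O→C prenyl shift to the ortho carbon C6. The fallback rejoins the route at 8.

Step 1.
- Risk: tetra- and pentaacetate mixtures that are hard to separate.
- Fallback: this sets out from 1 and changes the protecting-group class. MOMCl (4.5 equiv) and i-Pr2NEt in CH2Cl2, to which a chelated 5-OH is inert, give 3,7,2',4'-tetrakis-O-(methoxymethyl)morin F2. Putting this through the step 3 sequence with 5 passes through the tertiary 5-O-(1,1-dimethylallyl) ether F3 and the C6-prenyl dienone F4. It delivers 3,7,2',4'-tetrakis-O-(methoxymethyl)-6-prenylmorin F5. Brief treatment with 3 M HCl in MeOH at 50 °C removes the acetals, and the fallback rejoins the route at 9.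

Step 4.
- Risk: oxidative degradation of the pentahydroxyflavonol as its polyphenolate.
- Fallback: this sets out from 8 and replaces chemical base by biocatalysis. The aryl and enol acetates are hydrolysed by an esterase (porcine liver esterase or Candida rugosa lipase) in pH 6.5 phosphate buffer with 15 % acetone at 30 °C under N2. The product never sees basic pH. The fallback rejoins the route at 9 and makes no new compound (F0).

**Further compounds**
F1 | step 3 | 3,7,2',4'-tetra-O-acetyl-5-O-prenylmorin | O=c1c(OC(C)=O)c(-c2ccc(OC(C)=O)cc2OC(C)=O)oc2cc(OC(C)=O)cc(OCC=C(C)C)c12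
F2 | step 1 | 3,7,2',4'-tetrakis-O-(methoxymethyl)morin | O=c1c(OCOC)c(-c2ccc(OCOC)cc2OCOC)oc2cc(OCOC)cc(O)c12
F3 | step 1 | 3,7,2',4'-tetrakis-O-(methoxymethyl)-5-O-(1,1-dimethylallyl)morin | O=c1c(OCOC)c(-c2ccc(OCOC)cc2OCOC)oc2cc(OCOC)cc(OC(C)(C)C=C)c12
F4 | step 1 | C6-prenyl cyclohexa-2,4-dienone tautomer of F5 (racemic, transient) | CC(C)=CCC1C(OCOC)=CC2=C(C1=O)C(=O)C(OCOC)=C(O2)c1ccc(OCOC)cc1OCOC
F5 | step 1 | 3,7,2',4'-tetrakis-O-(methoxymethyl)-6-prenylmorin | CC(C)=CCc1c(OCOC)cc2oc(-c3ccc(OCOC)cc3OCOC)c(OCOC)c(=O)c2c1O
F0 | step 4 | none | none
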